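A direct plan would take the arene ready-made: ortho-metalation of N,N-diethyl-2,5-dimethoxybenzamide A1 and opening of (S)-epichlorohydrin A2 would give aryl epoxide A3.
The silyl dithiane linchpin 2-(tert-butyldimethylsilyl)-1,3-dithiane A4 would then join A3 to (S)-propylene oxide A5 by an anion relay, with in-flask succinylation of the last alkoxide, to give acid A6.
Hot acid would close the lactone from the diethylamide to give dithiane lactone A7, nickel desulfurization would give dimethyl ether A8, and a boron trihalide would finally free both phenols.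
Weakest: the last-step cleavage of both aryl methyl ethers, because a strong Lewis acid meets the lactone, the secondary succinate and the free acid on the final intermediate, and the chelated C8 ether tends to lag.
Weak: the three-component linchpin coupling, because four anionic events must run cleanly in one flask beside an electrophilic benzamide, only to install a carbon that ends as CH2, so the desulfurization after it builds nothing.
Weak: the lactonization of the hindered diethylamide, because it needs hot strong acid next to the secondary succinate and the thioketal, and spends a step on undoing the directing group.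

**Retrosynthetic overview** (target numbering: lactone C1, O2, C3, C4; arene C4a to C8a; side chain C1' to C5' counted from C3)
- Feature used: the hydroquinone ring C4a/C5/C6/C7/C8/C8a carries oxygen at C5 and C8 and only hydrogen at C6 and C7, which is the C4O2 pattern of succinic anhydride.
- Key disconnection: C4a–C5 and C8a–C8, a Diels–Alder benzannulation of 2,5-bis(trimethylsilyloxy)furan onto the C=C bond of a (6R)-6-alkyl-5,6-dihydro-2H-pyran-2-one; the oxygen bridge leaves as a disiloxane and the free 5,8-diol appears directly.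
- Ring order: lactone first (asymmetric hetero-Diels–Alder of an aldehyde with 1-methoxybutadiene forms C3–C4 and O2–C1 and sets C3, then acetal oxidation), benzene ring last.
- C4' comes from (S)-pent-4-en-2-ol, acylated at the outset with mono-tert-butyl succinate; hydroformylation supplies the aldehyde.
- Avoided by design: no aryl methyl ethers to cleave, no linchpin carbon to erase, no amide to lactonize; the only protecting group falls in the acid stage of the key step.

Key step: step 6

Assumption: the (1S,2R)-aminoindanol enantiomer of the chromium catalyst is taken to deliver the (2R) dihydropyran; should the first run show the opposite sense, the mirror-image catalyst would be used.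

**Step 1**
Reactants: 1 (S)-pent-4-en-2-ol; 2 4-tert-butoxy-4-oxobutanoic acid (mono-tert-butyl succinate)
Product: 3 tert-butyl (2S)-pent-4-en-2-yl butanedioate
Conditions: EDC·HCl (1.3 equiv), DMAP (0.2 equiv), CH2Cl2, 0 °C → rt
Reagents that add atoms: none
Why: Steglich esterification (carbodiimide activation, DMAP acyl transfer) acylates the secondary alcohol without breaking its C–O bond, so C4' stays (S) and the succinate is in place from the start.

**Step 2**
Reactants: 3 tert-butyl (2S)-pent-4-en-2-yl butanedioate
Product: 4 tert-butyl (2S)-6-oxohexan-2-yl butanedioate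
Conditions: Rh(acac)(CO)2 (0.5 mol %), Xantphos (2 mol %), CO/H2 (1:1, 10 bar), toluene, 80 °C
Reagents that add atoms: carbon monoxide, [C-]#[O+]
Why: Rhodium-catalysed hydroformylation with a wide-bite-angle diphosphine should favour anti-Markovnikov insertion and hence the linear aldehyde; the esters and the remote stereocenter are not touched.

**Step 3**
Reactants: 4 tert-butyl (2S)-6-oxohexan-2-yl butanedioate; 5 (E)-1-methoxybuta-1,3-diene
Product: 6 tert-butyl (2S)-5-[(2R,6R)-6-methoxy-3,6-dihydro-2H-pyran-2-yl]pentan-2-yl butanedioate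
Conditions: 5 (2 equiv), CrCl(L) (3 mol %; trivalent chromium; L = dianion of the Schiff base from 3-(1-adamantyl)-2-hydroxy-5-methylbenzaldehyde and (1S,2R)-1-aminoindan-2-ol), 4 Å MS, neat, rt
Reagents that add atoms: none
Why: This is a Lewis-acid-catalysed hetero-Diels–Alder reaction of an unbranched aliphatic aldehyde with a mono-oxygenated diene, the substrate pairing this catalyst type is known for; the aldehyde binds to the chiral chromium centre, endo approach should give the cis-2,6 adduct, and the catalyst (not the remote C4' centre) selects the aldehyde face and so sets the future C3 as (R).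

**Step 4**
Reactants: 6 tert-butyl (2S)-5-[(2R,6R)-6-methoxy-3,6-dihydro-2H-pyran-2-yl]pentan-2-yl butanedioate
Product: 8 tert-butyl (2S)-5-[(2R)-6-oxo-3,6-dihydro-2H-pyran-2-yl]pentan-2-yl butanedioate, via lactol 7 (not isolated)
Conditions: PPTS (0.2 equiv), acetone/H2O (4:1), rt; then TEMPO (0.1 equiv), PhI(OAc)2 (1.3 equiv), CH2Cl2, rt
Reagents that add atoms: water, O
Why: Mild hydrolysis of the allylic methyl acetal (PPTS should spare the tert-butyl ester) gives the lactol, which oxoammonium oxidation (TEMPO/PhI(OAc)2) should convert to the conjugated lactone; the acetal stereocenter disappears and the ring carbon bearing the chain is not touched.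

**Step 5**
Reactants: 9 succinic anhydride
Product: 10 2,5-bis(trimethylsilyloxy)furan
Conditions: TMSCl (2.3 equiv), Et3N (2.5 equiv), ZnCl2 (3 mol %), MeCN, rt → 40 °C; pentane extraction, distillation under reduced pressure
Reagents that add atoms: chlorotrimethylsilane, C[Si](C)(C)Cl
Why: Double O-silylation of the enolizable anhydride (silyl ketene acetal formation) is driven by formation of the aromatic furan and is a known preparation of this diene.

**Step 6 (key step)**
Reactants: 8 tert-butyl (2S)-5-[(2R)-6-oxo-3,6-dihydro-2H-pyran-2-yl]pentan-2-yl butanedioate; 10 2,5-bis(trimethylsilyloxy)furan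
Product: 14 Aspergimarin B, via oxa-bridged cycloadduct 11 (not isolated), via enedione 12 (not isolated), via tert-butyl ester 13 (not isolated)
Conditions: 10 (3 equiv), BHT (1 mol %), toluene (1 M), sealed tube, 110 °C; evaporate; TFA/CH2Cl2 (1:4), 0 °C, 15 min; then Et3SiH (5 equiv), TFA/CH2Cl2 (1:1), rt, under Ar
Reagents that add atoms: none
Why: Proposed new method: the electron-rich diene 10 should add in a thermal normal-demand [4+2] across the electron-poor C=C bond of lactone 8 to give the 7-oxanorbornene 11, whose bridging oxygen sits between two silyl ketal carbons; acid opens the bridge, hexamethyldisiloxane leaves, the cyclohex-2-ene-1,4-dione 12 tautomerizes to the hydroquinone 13, and the same acid then cleaves the tert-butyl ester while Et3SiH traps the cation. The closest known reaction type is the Diels–Alder benzannulation of 2,5-bis(silyloxy)furans with strongly activated dienophiles (maleic anhydride, quinones, acetylenedicarboxylates) to hydroquinones and quinones, together with thermal Diels–Alder reactions of 5,6-dihydro-2H-pyran-2-ones with silyloxy dienes; new is the pairing of this diene with a singly activated, cis-disubstituted lactone enoate. The benzene ring closes by intermolecular [4+2] annulation onto the preformed lactone (bonds C4a–C5 and C8a–C8), so the core is completed lactone first, arene second. No new stereocenter survives: the four sp3 centres of 11 are erased on aromatization, so neither endo/exo, facial nor regiochemical control is needed (the diene is C2v-symmetric), and C3 and C4' lie away from every reacting bond and are not epimerizable. The one selectivity required is cycloaddition at C2/C5 of the furan and not Michael-type attack through C3, which the absence of any Lewis acid under neutral thermal conditions should secure.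

**Compound list**
1 | (S)-pent-4-en-2-ol | C[C@H](O)CC=C | starting material
2 | 4-tert-butoxy-4-oxobutanoic acid (mono-tert-butyl succinate) | CC(C)(C)OC(=O)CCC(=O)O | starting material
3 | tert-butyl (2S)-pent-4-en-2-yl butanedioate | C=CC[C@H](C)OC(=O)CCC(=O)OC(C)(C)C | intermediate
4 | tert-butyl (2S)-6-oxohexan-2-yl butanedioate | O=CCCC[C@H](C)OC(=O)CCC(=O)OC(C)(C)C | intermediate
5 | (E)-1-methoxybuta-1,3-diene | CO/C=C/C=C | starting material
6 | tert-butyl (2S)-5-[(2R,6R)-6-methoxy-3,6-dihydro-2H-pyran-2-yl]pentan-2-yl butanedioate | CO[C@H]1C=CC[C@@H](CCC[C@H](C)OC(=O)CCC(=O)OC(C)(C)C)O1 | intermediate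
7 | tert-butyl (2S)-5-[(2R)-6-hydroxy-3,6-dihydro-2H-pyran-2-yl]pentan-2-yl butanedioate (lactol, anomer mixture) | OC1C=CC[C@@H](CCC[C@H](C)OC(=O)CCC(=O)OC(C)(C)C)O1 | intermediate (not isolated)
8 | tert-butyl (2S)-5-[(2R)-6-oxo-3,6-dihydro-2H-pyran-2-yl]pentan-2-yl butanedioate | O=C1C=CC[C@@H](CCC[C@H](C)OC(=O)CCC(=O)OC(C)(C)C)O1 | intermediate
9 | succinic anhydride | O=C1CCC(=O)O1 | starting material
10 | 2,5-bis(trimethylsilyloxy)furan | C[Si](C)(C)Oc1ccc(O[Si](C)(C)C)o1 | intermediate
11 | tert-butyl (2S)-5-[(3R)-1-oxo-5,8-bis(trimethylsilyloxy)-3,4,4a,5,8,8a-hexahydro-1H-5,8-epoxyisochromen-3-yl]pentan-2-yl butanedioate (ring-fusion and bridgehead centres as a mixture) | O=C1O[C@H](CCC[C@H](C)OC(=O)CCC(=O)OC(C)(C)C)CC2C1C3(O[Si](C)(C)C)C=CC2(O[Si](C)(C)C)O3 | intermediate (not isolated)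
12 | tert-butyl (2S)-5-[(3R)-1,5,8-trioxo-3,4,4a,5,8,8a-hexahydro-1H-isochromen-3-yl]pentan-2-yl butanedioate | O=C1O[C@H](CCC[C@H](C)OC(=O)CCC(=O)OC(C)(C)C)CC2C1C(=O)C=CC2=O | intermediate (not isolated)
13 | tert-butyl (2S)-5-[(3R)-5,8-dihydroxy-1-oxo-3,4-dihydro-1H-isochromen-3-yl]pentan-2-yl butanedioate | C[C@@H](CCC[C@@H]1Cc2c(O)ccc(O)c2C(=O)O1)OC(=O)CCC(=O)OC(C)(C)C | intermediate (not isolated)
14 | Aspergimarin B, 4-({(2S)-5-[(3R)-5,8-dihydroxy-1-oxo-3,4-dihydro-1H-isochromen-3-yl]pentan-2-yl}oxy)-4-oxobutanoic acid | C[C@@H](CCC[C@@H]1Cc2c(O)ccc(O)c2C(=O)O1)OC(=O)CCC(=O)O | target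

**Step count and risks**
Total steps: 6. Longest linear sequence: 5 (steps 1, 2, 3, 4, 6).

Steps most likely to fail:

1. Step 6 (proposed new method). The cycloaddition may be too slow for a singly activated, cis-disubstituted enoate, so that the diene is lost to thermal decomposition or reacts through C3 in a Michael sense instead. The fallback uses known reaction types only, sets out from 8 and comes back at 12. A thermal Diels–Alder reaction of 8 with the open-chain, non-aromatic and therefore more reactive (1E,3E)-1,4-bis(trimethylsilyloxy)buta-1,3-diene (xylene, 130 °C) should give tert-butyl (2S)-5-[(3R)-1-oxo-5,8-bis(trimethylsilyloxy)-3,4,4a,5,8,8a-hexahydro-1H-isochromen-3-yl]pentan-2-yl butanedioate F1. Mild acid (AcOH/THF/H2O, rt) should free tert-butyl (2S)-5-[(3R)-5,8-dihydroxy-1-oxo-3,4,4a,5,8,8a-hexahydro-1H-isochromen-3-yl]pentan-2-yl butanedioate F2. Dess–Martin periodinane should oxidize both allylic alcohols to enedione 12, which is then taken through the acid stage of step 6 (tautomerization to 13, ester cleavage to 14).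

2. Step 3. Facial selectivity may be insufficient, or of the opposite sense, with this flexible aldehyde, or the ester groups may slow the catalyst. The fallback sets out from 4 and comes back at 8. Brown allylation with (−)-B-allyldiisopinocampheylborane (the reagent enantiomer expected to give the (6R) alcohol; Et2O, −78 °C, buffered NaBO3 work-up) should give tert-butyl (2S,6R)-6-hydroxynon-8-en-2-yl butanedioate F3. Acryloyl chloride and i-Pr2NEt should give tert-butyl (2S,6R)-6-(prop-2-enoyloxy)non-8-en-2-yl butanedioate F4. Ring-closing metathesis with second-generation Grubbs catalyst (CH2Cl2, 40 °C) should then close the lactone 8 directly.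

3. Step 2. Regiocontrol may be lost to the branched aldehyde, or the terminal alkene may isomerize to unreactive internal alkenes. The fallback sets out from 3 and comes back at 4. Cross-metathesis with crotonaldehyde (second-generation Hoveyda–Grubbs catalyst, CH2Cl2, 40 °C) should give tert-butyl (2S,4E)-6-oxohex-4-en-2-yl butanedioate F5, and hydrogenation of the conjugated C=C bond (H2, Pd/C, EtOAc) should give aldehyde 4.

**Further compounds**
F1 | step 6 | tert-butyl (2S)-5-[(3R)-1-oxo-5,8-bis(trimethylsilyloxy)-3,4,4a,5,8,8a-hexahydro-1H-isochromen-3-yl]pentan-2-yl butanedioate | O=C1O[C@H](CCC[C@H](C)OC(=O)CCC(=O)OC(C)(C)C)CC2C1C(O[Si](C)(C)C)C=CC2O[Si](C)(C)C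
F2 | step 6 | tert-butyl (2S)-5-[(3R)-5,8-dihydroxy-1-oxo-3,4,4a,5,8,8a-hexahydro-1H-isochromen-3-yl]pentan-2-yl butanedioate | O=C1O[C@H](CCC[C@H](C)OC(=O)CCC(=O)OC(C)(C)C)CC2C1C(O)C=CC2O
F3 | step 3 | tert-butyl (2S,6R)-6-hydroxynon-8-en-2-yl butanedioate | C=CC[C@H](O)CCC[C@H](C)OC(=O)CCC(=O)OC(C)(C)C
F4 | step 3 | tert-butyl (2S,6R)-6-(prop-2-enoyloxy)non-8-en-2-yl butanedioate | C=CC[C@H](OC(=O)C=C)CCC[C@H](C)OC(=O)CCC(=O)OC(C)(C)C
F5 | step 2 | tert-butyl (2S,4E)-6-oxohex-4-en-2-yl butanedioate | O=C/C=C/C[C@H](C)OC(=O)CCC(=O)OC(C)(C)C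
A1 | direct plan | N,N-diethyl-2,5-dimethoxybenzamide | CCN(CC)C(=O)c1cc(OC)ccc1OC
A2 | direct plan | (S)-epichlorohydrin, (2S)-2-(chloromethyl)oxirane | ClC[C@@H]1CO1
A3 | direct plan | N,N-diethyl-3,6-dimethoxy-2-[(2S)-oxiran-2-ylmethyl]benzamide | CCN(CC)C(=O)c1c(C[C@H]2CO2)c(OC)ccc1OC
A4 | direct plan | 2-(tert-butyldimethylsilyl)-1,3-dithiane | CC(C)(C)[Si](C)(C)C1SCCCS1
A5 | direct plan | (S)-propylene oxide, (2S)-2-methyloxirane | C[C@H]1CO1
A6 | direct plan | 4-{[(2S)-1-{2-[(2S)-2-[(tert-butyldimethylsilyl)oxy]-3-[2-(diethylcarbamoyl)-3,6-dimethoxyphenyl]propyl]-1,3-dithian-2-yl}propan-2-yl]oxy}-4-oxobutanoic acid | CCN(CC)C(=O)c1c(C[C@H](O[Si](C)(C)C(C)(C)C)CC2(C[C@H](C)OC(=O)CCC(=O)O)SCCCS2)c(OC)ccc1OC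
A7 | direct plan | 4-{[(2S)-1-(2-{[(3S)-5,8-dimethoxy-1-oxo-3,4-dihydro-1H-isochromen-3-yl]methyl}-1,3-dithian-2-yl)propan-2-yl]oxy}-4-oxobutanoic acid | COc1ccc(OC)c2C(=O)O[C@H](CC3(C[C@H](C)OC(=O)CCC(=O)O)SCCCS3)Cc12
A8 | direct plan | 4-({(2S)-5-[(3R)-5,8-dimethoxy-1-oxo-3,4-dihydro-1H-isochromen-3-yl]pentan-2-yl}oxy)-4-oxobutanoic acid | COc1ccc(OC)c2C(=O)O[C@H](CCC[C@H](C)OC(=O)CCC(=O)O)Cc12
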